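The numbers of this flask stand for no real mixture.

A small charge of initiator goes into a flask of free monomer, and I want the chain length and the monomer reacted after some days.

free monomer 0.26 M; initiator 2.5 mol%; time 10 d

    2 living end → dead end A (k1 = 0.153 M⁻¹ min⁻¹)
    free monomer + living end → monomer in chains + living end, rate k2*[living end]*[free monomer] (k2 = 0.278 M⁻¹ min⁻¹)
    free monomer + initiator → living end + monomer in chains (k3 = 0.136 M⁻¹ min⁻¹)
    initiator → spent initiator B (k4 = 0.0168 min⁻¹)

1. average number of monomer units in a chain (chains begun, living or dead) at 10 d
2. part of the free monomer that has reacted at 10 d

A molecule of initiator has two fates: it meets free monomer and begins a chain, or it falls apart to spent initiator B. At the charged monomer, the first goes at 0.0354 min⁻¹ and the second at 0.0168 min⁻¹, so beginning a chain is the faster fate. The share of the charged initiator that begins a chain is then 67.8%, the first rate over the sum of both; polymer chemists call this the initiator efficiency.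

chains begun = 67.8% × 0.00650 M = 0.00441 M

Holding the monomer at its charge is fair here. The initiator's half-life by both fates at the charged monomer is 13.3 min, far shorter than the 9.43 h that is the half-life of free monomer with living ends held at 0.00441 M.

I let the chains begin at the start, and the living ends then die in pairs. Their number falls by a factor that grows in a straight line with time, reaching 20.4 at 10 d. Free monomer falls as that factor raised to the power 0.908, taken negative:

part reacted = 93.5%

units per chain = 93.5% × 0.26 M / 0.00441 M = 55.2

The forecast gives 56 (from 52 to 60) and 93.5% (from 91% to 95.5%), with “roughly two-thirds of it (about 0.0043 M) starting chains in competition with its own decay”.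

The flask gives 55.6 units per chain and 93.7% reacted at 10 d, against my 55.2 and 93.5%. In this flask initiator stands at 0% of its charge and spent initiator B at 0.00212 M out of 0.00650 M charged, which leaves a chain-starting share of 67.3% against my 67.8%. The neighbouring flask with 6.2 mol% of initiator, read at the same time, has 97.3% of its free monomer reacted; dividing that by its loading and the same share gives 23.1 units per chain, and that neighbouring flask gives 23.5.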